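**Strategy**

Ring A (C1–C5, C10) is closed last by a formal [3+3] union of the C4–C5–C10 unit of an enantiopure ring B (C5–C10) with a three-carbon allyl dianion equivalent. The feature used is the C6 carbonyl of ring B: C4 and C10 both hang on C5 and are both β to C6. A 3-silylallyl unit is first parked on C6; in one pot an anionic oxy-Cope shift then carries it to C10 (C1–C10, angular methyl stereocentre) and the freed allylsilane closes onto the isopropylidene ketone at C4 (C3–C4). The precursor is a bicyclic tertiary carbinol built from a menthyloxybutenolide that supplies C8, C9, C11, C12 and the absolute configuration.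

Key step: step 5

Remarks: atoms carry drimane numbers (C4 gem-dimethyl carbon, C5 ring-fusion CH, C6 oxygenated carbon, C8 and C9 carboxyl-bearing carbons, C10 angular-methyl carbon; C11 and C12 are the carboxyl carbons on C9 and C8). β is the face of ring B that carries C11, C12 and the C10 methyl. Assumption: 1, 2, 7, 9 and 17 are bought (2 is otherwise two known steps from furfural and (+)-menthol).

**Route**

Step 1
Reactants: 1 (E)-4-methoxypent-3-en-2-one; 2 (5S)-5-[(1S,2R,5S)-menthyloxy]furan-2(5H)-one
Product: 5 cis-fused enone lactone (3S,3aS,7aS)-3-[(1S,2R,5S)-menthyloxy]-7-methyl-3a,4-dihydro-2-benzofuran-1,5(3H,7aH)-dione (ring B with C6 ketone and C5=C10–CH3; lactone C11 on C9 and acetal C12 on C8; 8S,9S,12S), via lithium dienolate 3 (not isolated), via lithium lactone enolate 4 (not isolated)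
Conditions: LiN(iPr)2, THF, −78 °C (1 → 3); then 2, −78 → 0 °C; NH4Cl aq
Reagents that add atoms: none
Why: Tandem double Michael annulation (the anionic equivalent of a Diels–Alder reaction): the kinetic α′-enolate of the vinylogous ester should add through C7 to the butenolide anti to the menthyloxy group (sets C8), the lactone enolate should then close ring B on C10 from the side of C7 (cis fusion, sets C9), and loss of methoxide should give the enone.

Step 2
Reactants: 5 cis-fused enone lactone
Product: 6 C5-iodo enone lactone (iodine on the α-carbon C5 of the enone; 8S,9S,12S unchanged)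
Conditions: I2, pyridine, CH2Cl2, 0 → 23 °C
Reagents that add atoms: iodine, II
Why: Pyridine-assisted α-iodination of the enone (addition–iodination–elimination) should place iodine on C5 without touching C8, C9 or C12.

Step 3
Reactants: 6 C5-iodo enone lactone; 7 tributyl(prop-1-en-2-yl)stannane
Product: 8 C5-isopropenyl dienone lactone (C6 ketone, C5=C10–CH3, prop-1-en-2-yl on C5 supplying C4 and both future C4 methyl carbons)
Conditions: Pd2(dba)3 (cat.), AsPh3, CuI, DMF, 23 → 50 °C
Reagents that add atoms: tributyl(prop-1-en-2-yl)stannane, CC(=C)[Sn](CCCC)(CCCC)CCCC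
Why: Stille coupling of an α-iodoenone with an alkenylstannane is a neutral, well-precedented C–C coupling that tolerates the lactone acetal; no stereocentre is involved.

Step 4
Reactants: 8 C5-isopropenyl dienone lactone; 9 allyltrimethylsilane
Product: 11 tertiary carbinol (C6 carries β-OH and, on the α-face, the (E)-CH2–CH=CH–SiMe3 chain; C5=C10 and the isopropenyl group retained), via [1-(trimethylsilyl)allyl]lithium 10 (not isolated)
Conditions: s-BuLi, TMEDA, THF, −78 → −30 °C (9 → 10); then 8, −78 °C; NH4Cl aq
Reagents that add atoms: allyltrimethylsilane, C=CC[Si](C)(C)C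
Why: 1,2-Addition of the silyl-stabilised allyl anion, which bonds to ketones through its unsilylated terminus, should occur at the C6 ketone from the convex α-face of the cis-fused bicycle (setting C6) and faster than lactone attack or enolisation at −78 °C.

Step 5
Reactants: 11 tertiary carbinol
Product: 14 tricyclic Δ1 keto lactone acetal (trans-decalin with 5α-H and 10β-CH3, C1=C2, C4 gem-dimethyl, C6 ketone, lactone acetal on C8/C9), via potassium dienolate 12 (not isolated), via allylsilane enone 13 (not isolated)
Conditions: KN(SiMe3)2, 18-crown-6, THF, 0 → 23 °C; then t-BuOH (1 equiv), Bu4NF, THF–DMF, 23 °C; NH4Cl aq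
Reagents that add atoms: none
Why: The potassium alkoxide of 11 should undergo an anionic oxy-Cope [3,3] shift that breaks the temporary C6–C3 bond and forms C1–C10, giving dienolate 12 with an allylsilane on C10; protonation should give the conjugated isopropylidene ketone 13, and fluoride should then trigger a desilylative intramolecular Michael addition (Hosomi–Sakurai type) of the allylsilane terminus C3 to C4, forming C3–C4. The closest known reaction types are the 1,2-addition/anionic oxy-Cope sequence used as a conjugate allylation of 3-methylcyclohexenones and the fluoride-promoted intramolecular addition of allylsilanes to enones. Ring A closes in a 6-endo-trig mode (the C4=C5 bond lies inside the new ring) with SE2′ transposition of the allyl unit, so the ring A alkene ends at C1=C2. C10 is set by suprafacial chirality transfer from C6 (the chain leaves the α-face of C6 and arrives on the α-face of C10, leaving the methyl β), and C5 is set by protonation of the final enolate on the α-face, which is also the trans ring fusion expected at equilibrium. The step needs the concerted shift to outrun alkoxide fragmentation and the 1,4-closure to outrun 1,2-attack at C6 or protodesilylation; the crown-ether-separated alkoxide and the extra conjugation of the forming dienolate favour the shift, and the 1,2-adduct is a reversible alkoxide whereas the 1,4-adduct is a stable enolate.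

Step 6
Reactants: 14 tricyclic Δ1 keto lactone acetal
Product: 15 saturated tricyclic keto lactone acetal (5S,8S,9S,10S,12S; C6 ketone)
Conditions: H2 (1 atm), Pd on carbon (Pd/C), EtOAc, 23 °C
Reagents that add atoms: none
Why: Heterogeneous hydrogenation should saturate the cis-disubstituted C1=C2 alkene while ketone, lactone and acetal stay intact; no stereocentre changes.

Step 7
Reactants: 15 saturated tricyclic keto lactone acetal
Product: 16 6β-alcohol (6R; axial hydroxyl)
Conditions: NaBH4, MeOH–THF, 0 °C
Reagents that add atoms: none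
Why: Hydride reduction should occur from the open α-face of C6, because the β-face is blocked by the axial C10 and C4 methyls and by C12, giving the axial 6β-alcohol; the lactone is not reduced by NaBH4 at 0 °C.

Step 8
Reactants: 16 6β-alcohol; 17 (2E,4E,6E)-octa-2,4,6-trienoic acid
Product: 19 6β-[(2E,4E,6E)-octa-2,4,6-trienoyloxy] lactone acetal, via mixed anhydride 18 (not isolated)
Conditions: 17, 2,4,6-Cl3C6H2COCl, Et3N, THF, 23 °C; then 16, DMAP, toluene, 60 °C
Reagents that add atoms: (2E,4E,6E)-octa-2,4,6-trienoic acid, C/C=C/C=C/C=C/C(=O)O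
Why: Yamaguchi esterification should transfer the trienoyl group through its acylpyridinium to the hindered 6β-hydroxyl with retention at C6, while the lactone acetal keeps C12 non-electrophilic so that no 6,12-lactone can form.

Step 9
Reactants: 19 6β-trienoate lactone acetal
Product: 20 lactol (C12 hemiacetal, mixture at C12; ring tautomer of the C12 aldehyde / C11 acid)
Conditions: CF3CO2H–H2O–THF, 23 °C
Reagents that add atoms: water, O
Why: Acid hydrolysis of the acyloxy/alkoxy acetal at C12 should release (+)-menthol and give the lactol, whose cis-fused ring form shields C8 from epimerisation; the hindered C6 ester should survive.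

Step 10
Reactants: 20 lactol
Product: 21 (5S,6R,8S,9S,10S)-6-[(2E,4E,6E)-octa-2,4,6-trienoyloxy]drimane-11,12-dioic acid (target)
Conditions: NaClO2, NaH2PO4, 2-methylbut-2-ene, t-BuOH–H2O, 0 → 23 °C
Reagents that add atoms: sodium chlorite, [Na+].[O-]Cl=O
Why: Pinnick oxidation should convert the lactol through its open aldehyde form into the C12 carboxylic acid, with the chlorine scavenger protecting the triene and without enolisation at C8, giving the cis-8,9-diacid.

**Compound list**

1 | (E)-4-methoxypent-3-en-2-one | CC(=O)/C=C(\C)OC | starting material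
2 | (5S)-5-[(1S,2R,5S)-menthyloxy]furan-2(5H)-one | C[C@H]1CC[C@@H]([C@H](C1)O[C@H]2OC(=O)C=C2)C(C)C | starting material
3 | lithium 4-methoxypenta-1,3-dien-2-olate | [Li+].[O-]C(=C)/C=C(\C)OC | intermediate
4 | lithium lactone enolate of the Michael adduct (C7–C8 formed) | [Li+].[O-]C1=C[C@H](CC(=O)/C=C(\C)OC)[C@@H](O[C@H]2C[C@@H](C)CC[C@@H]2C(C)C)O1 | intermediate
5 | cis-fused enone lactone (8S,9S,12S) | O=C1C[C@@H]2[C@@H](O[C@H]3C[C@@H](C)CC[C@@H]3C(C)C)OC(=O)[C@@H]2C(C)=C1 | intermediate
6 | C5-iodo enone lactone | O=C1C[C@@H]2[C@@H](O[C@H]3C[C@@H](C)CC[C@@H]3C(C)C)OC(=O)[C@@H]2C(C)=C1I | intermediate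
7 | tributyl(prop-1-en-2-yl)stannane | CC(=C)[Sn](CCCC)(CCCC)CCCC | starting material
8 | C5-isopropenyl dienone lactone | O=C1C[C@@H]2[C@@H](O[C@H]3C[C@@H](C)CC[C@@H]3C(C)C)OC(=O)[C@@H]2C(C)=C1C(C)=C | intermediate
9 | allyltrimethylsilane | C=CC[Si](C)(C)C | starting material
10 | [1-(trimethylsilyl)allyl]lithium | [Li+].C=C[CH-][Si](C)(C)C | intermediate
11 | tertiary carbinol (6β-OH, 6α-(E)-3-(trimethylsilyl)allyl) | O[C@]1(C/C=C/[Si](C)(C)C)C[C@@H]2[C@@H](O[C@H]3C[C@@H](C)CC[C@@H]3C(C)C)OC(=O)[C@@H]2C(C)=C1C(C)=C | intermediate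
12 | potassium dienolate after the oxy-Cope shift (10β-CH3, 10α-CH(SiMe3)CH=CH2) | C=C(C)C1=C([O-])C[C@@H]2[C@@H](O[C@H]3C[C@@H](C)CC[C@@H]3C(C)C)OC(=O)[C@@H]2[C@@]1(C)C([Si](C)(C)C)C=C.[K+] | intermediate
13 | allylsilane isopropylidene ketone | CC(C)=C1C(=O)C[C@@H]2[C@@H](O[C@H]3C[C@@H](C)CC[C@@H]3C(C)C)OC(=O)[C@@H]2[C@@]1(C)C([Si](C)(C)C)C=C | intermediate
14 | tricyclic Δ1 keto lactone acetal (5α-H, 10β-CH3) | O=C1C[C@@H]3[C@@H](O[C@H]4C[C@@H](C)CC[C@@H]4C(C)C)OC(=O)[C@@H]3[C@@]2(C)C=CCC(C)(C)[C@H]12 | intermediate
15 | saturated tricyclic keto lactone acetal | O=C1C[C@@H]3[C@@H](O[C@H]4C[C@@H](C)CC[C@@H]4C(C)C)OC(=O)[C@@H]3[C@@]2(C)CCCC(C)(C)[C@H]12 | intermediate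
16 | 6β-alcohol | O[C@@H]1C[C@@H]3[C@@H](O[C@H]4C[C@@H](C)CC[C@@H]4C(C)C)OC(=O)[C@@H]3[C@@]2(C)CCCC(C)(C)[C@H]12 | intermediate
17 | (2E,4E,6E)-octa-2,4,6-trienoic acid | C/C=C/C=C/C=C/C(=O)O | starting material
18 | (2E,4E,6E)-octa-2,4,6-trienoic 2,4,6-trichlorobenzoic anhydride | C/C=C/C=C/C=C/C(=O)OC(=O)c1c(Cl)cc(Cl)cc1Cl | intermediate
19 | 6β-trienoate lactone acetal | C/C=C/C=C/C=C/C(=O)O[C@@H]1C[C@@H]3[C@@H](O[C@H]4C[C@@H](C)CC[C@@H]4C(C)C)OC(=O)[C@@H]3[C@@]2(C)CCCC(C)(C)[C@H]12 | intermediate
20 | 6β-trienoate lactol | C/C=C/C=C/C=C/C(=O)O[C@@H]1C[C@@H]3C(O)OC(=O)[C@@H]3[C@@]2(C)CCCC(C)(C)[C@H]12 | intermediate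
21 | (5S,6R,8S,9S,10S)-6-[(2E,4E,6E)-octa-2,4,6-trienoyloxy]drimane-11,12-dioic acid | C/C=C/C=C/C=C/C(=O)O[C@@H]1C[C@H](C(=O)O)[C@H](C(=O)O)[C@@]2(C)CCCC(C)(C)[C@H]12 | target

**Totals**

Total step count: 10. Longest linear sequence: 10 steps (1 and 2 to 21).

**Steps most likely to fail**

Step 5. The [3,3] shift may lose stereochemical fidelity through fragmentation and recombination of the alkoxide, and protodesilylation or 1,2-attack at C6 may outrun the ring closure. The fallback sets out from 8 and returns at 15, forming the two bonds in separate operations. Allylmagnesium bromide (THF, −78 °C) should add to C6 to give the silicon-free 6α-allyl carbinol F1. KH and 18-crown-6 should effect the anionic oxy-Cope shift, and aqueous work-up with base equilibration should give the 10α-allyl isopropylidene ketone F2. Hydroboration with 9-BBN followed by ICl/NaOAc should give the primary iodide F3. Bu3SnH and AIBN in benzene at 80 °C should then close ring A by 6-endo radical conjugate addition of C3 to C4, with hydrogen delivered to C5 on the α-face, giving 15.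

Step 4. The silylallyl anion may attack the lactone carbonyl, bond through its silylated carbon, or add to the wrong face of C6. The fallback sets out from 8 and returns at 14. Barbier propargylation (propargyl bromide, Zn, THF–NH4Cl aq) should spare the lactone and give the homopropargyl carbinol F4. Hydrosilylation of the terminal alkyne (Et3SiH, Pt2[(CH2=CHSiMe2)2O]3 cat.) should give the (E)-vinylsilane carbinol F5. F5 should give 14 under the conditions of step 5.

Step 8. Acyl transfer to the 6β-hydroxyl, which is shielded by three syn-axial groups, may be too slow, so that the activated trienoic acid is lost to side reactions. The fallback sets out from 16 and returns at 19. The potassium alkoxide of 16 (KN(SiMe3)2, THF, −78 °C) should be acylated by the small 2-(diethoxyphosphoryl)acetyl chloride to give the phosphonoacetate F6. A Horner–Wadsworth–Emmons reaction with (2E,4E)-hexa-2,4-dienal (LiCl, DBU, MeCN) should then build the (2E)-alkene and give 19.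

Further compounds
F1 | step 5 | 6α-allyl-6β-hydroxy carbinol | O[C@]1(CC=C)C[C@@H]2[C@@H](O[C@H]3C[C@@H](C)CC[C@@H]3C(C)C)OC(=O)[C@@H]2C(C)=C1C(C)=C
F2 | step 5 | 10α-allyl isopropylidene ketone | CC(C)=C1C(=O)C[C@@H]2[C@@H](O[C@H]3C[C@@H](C)CC[C@@H]3C(C)C)OC(=O)[C@@H]2[C@@]1(C)CC=C
F3 | step 5 | 10α-(3-iodopropyl) isopropylidene ketone | CC(C)=C1C(=O)C[C@@H]2[C@@H](O[C@H]3C[C@@H](C)CC[C@@H]3C(C)C)OC(=O)[C@@H]2[C@@]1(C)CCCI
F4 | step 4 | 6α-propargyl-6β-hydroxy carbinol | O[C@]1(CC#C)C[C@@H]2[C@@H](O[C@H]3C[C@@H](C)CC[C@@H]3C(C)C)OC(=O)[C@@H]2C(C)=C1C(C)=C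
F5 | step 4 | 6α-[(E)-3-(triethylsilyl)allyl]-6β-hydroxy carbinol | O[C@]1(C/C=C/[Si](CC)(CC)CC)C[C@@H]2[C@@H](O[C@H]3C[C@@H](C)CC[C@@H]3C(C)C)OC(=O)[C@@H]2C(C)=C1C(C)=C
F6 | step 8 | 6β-(diethoxyphosphoryl)acetate | CCOP(=O)(OCC)CC(=O)O[C@@H]1C[C@@H]3[C@@H](O[C@H]4C[C@@H](C)CC[C@@H]4C(C)C)OC(=O)[C@@H]3[C@@]2(C)CCCC(C)(C)[C@H]12
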